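**Plan**
- Ring locants: C1 = C(Me)OH, C2 = quaternary C(Me) bearing the side chain, C3 = CH(3-hydroxypropyl), C4 = alkylidene carbon, C5/C6 = CH2. C1–C2–C3 are contiguous, the C1–O bond is anti to C2–C3 and C4 sits next to C3. This is the pattern left when a tetrasubstituted epoxide (C1/C2) is opened at C2 by a 2-(silylmethyl)alkene (C4=C3).
- Cuts: the side-chain CH2–C(Me)= bond (B-alkyl Suzuki), the CHO and Me on the exocyclic carbon (two couplings on a C4=CBr2 unit from the C4 ketone), the ring bond C2–C3 (epoxide–allylsilane closure), and the acyclic chain at the two alkynes of 1,5-hexadiyne.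
- Forward: one alkyne becomes the allylsilane (carbocupration/alkylation), the other the E-allylic alcohol (anti-carbomagnesiation/methylation); Sharpless epoxide, vinyl epoxide, the single ring closes in step 11; methylene to ketone to enal precursor; side chain joined in step 22; oxidation and desilylation.
- Stereochemistry: C1 and C2 from one Sharpless epoxidation (C1 kept, C2 inverted on ring closure); C3 from the chair of the closure and the allylsilane geometry; the side-chain carbinol from an asymmetric transfer hydrogenation; alkene geometries from geranyl chloride, hydrozirconation and site-selective coupling.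

Key step: step 11

Remark: the facial sense of the transfer hydrogenation in step 19 is assigned by letting the alkynyl group play the role of the aryl group of an aryl ketone; should it prove opposite, the (S,S)-catalyst is used.

**Route**

Step 1
Reactants: 1 1,5-hexadiyne
Product: 3 trimethyl(hexa-1,5-diyn-1-yl)silane, via lithium acetylide 2 (not isolated)
Conditions: n-BuLi (1 equiv), THF, −78 °C; TMSCl; 1 used in excess (3 equiv)
Reagents that add atoms: chlorotrimethylsilane, C[Si](C)(C)Cl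
Why: Deprotonation and C-silylation of a terminal alkyne; the excess of diyne should hold back double silylation, and the silyl group masks one alkyne for steps 4 and 5.

Step 2
Reactants: 4 3-bromopropan-1-ol
Product: 5 (3-bromopropoxy)(tert-butyl)diphenylsilane
Conditions: TBDPSCl, imidazole, CH2Cl2, rt
Reagents that add atoms: tert-butyl(chloro)diphenylsilane, CC(C)(C)[Si](Cl)(c1ccccc1)c1ccccc1
Why: Standard silylation of a primary alcohol; the TBDPS ether is chosen to survive organometallics, carbonate/methanol, Lewis acid and periodic acid.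

Step 3
Reactants: 5 (3-bromopropoxy)(tert-butyl)diphenylsilane
Product: 6 tert-butyl(3-iodopropoxy)diphenylsilane
Conditions: NaI, acetone, reflux
Reagents that add atoms: sodium iodide, [Na+].[I-]
Why: Finkelstein exchange gives the primary iodide needed for alkylation of an alkenylcopper.

Step 4
Reactants: 3 trimethyl(hexa-1,5-diyn-1-yl)silane; 6 tert-butyl(3-iodopropoxy)diphenylsilane
Product: 8 tert-butyl{[(4Z)-5-[(trimethylsilyl)methyl]-9-(trimethylsilyl)non-4-en-8-yn-1-yl]oxy}diphenylsilane, via alkenylcopper 7 (not isolated)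
Conditions: Me3SiCH2MgCl, CuBr·SMe2, Et2O, −35 → −5 °C, then 3; then 6, HMPA, P(OEt)3, −30 °C → rt
Reagents that add atoms: (trimethylsilyl)methylmagnesium chloride, C[Si](C)(C)C[Mg]Cl
Why: Normant carbocupration adds the silylmethyl group and copper syn across the terminal alkyne (carbon to the internal position), and alkylation of the alkenylcopper with retention places the propyl arm cis to CH2SiMe3 and trans to the tether; the silylated alkyne does not react.

Step 5
Reactants: 8 tert-butyl{[(4Z)-5-[(trimethylsilyl)methyl]-9-(trimethylsilyl)non-4-en-8-yn-1-yl]oxy}diphenylsilane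
Product: 9 tert-butyl{[(4Z)-5-[(trimethylsilyl)methyl]non-4-en-8-yn-1-yl]oxy}diphenylsilane
Conditions: K2CO3, MeOH/THF, rt
Reagents that add atoms: none
Why: Methanolysis cleaves only the alkynyl C–Si bond; the allylsilane and the TBDPS ether are stable to carbonate in methanol.

Step 6
Reactants: 9 tert-butyl{[(4Z)-5-[(trimethylsilyl)methyl]non-4-en-8-yn-1-yl]oxy}diphenylsilane
Product: 11 (6Z)-10-[(tert-butyldiphenylsilyl)oxy]-6-[(trimethylsilyl)methyl]dec-6-en-2-yn-1-ol, via lithium acetylide 10 (not isolated)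
Conditions: n-BuLi, THF, −78 °C; (CH2O)n, −78 °C → rt
Reagents that add atoms: formaldehyde (as paraformaldehyde), C=O
Why: Hydroxymethylation of a lithium acetylide gives the propargylic alcohol needed for the directed carbometalation.

Step 7
Reactants: 11 (6Z)-10-[(tert-butyldiphenylsilyl)oxy]-6-[(trimethylsilyl)methyl]dec-6-en-2-yn-1-ol
Product: 13 (2E,6Z)-10-[(tert-butyldiphenylsilyl)oxy]-2,3-dimethyl-6-[(trimethylsilyl)methyl]deca-2,6-dien-1-ol, via alkenylmagnesium chelate 12 (not isolated)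
Conditions: MeMgBr (4 equiv), CuI (15 mol%), THF, 0 °C → rt; then MeI, 0 °C → rt
Reagents that add atoms: methylmagnesium bromide, C[Mg]Br; iodomethane, CI
Why: Copper-catalysed anti-carbomagnesiation of a propargylic alcohol (Duboudin–Jousseaume) puts methyl on C-2 and magnesium on C-3 cis to CH2O in a five-membered chelate, and copper-catalysed methylation with retention gives the E-alkene with the two methyl groups trans.

Step 8
Reactants: 13 (2E,6Z)-10-[(tert-butyldiphenylsilyl)oxy]-2,3-dimethyl-6-[(trimethylsilyl)methyl]deca-2,6-dien-1-ol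
Product: 14 [(2S,3S)-3-{(3Z)-7-[(tert-butyldiphenylsilyl)oxy]-3-[(trimethylsilyl)methyl]hept-3-en-1-yl}-2,3-dimethyloxiran-2-yl]methanol
Conditions: Ti(Oi-Pr)4, L-(+)-DIPT, t-BuOOH, 4 Å MS, CH2Cl2, −25 °C
Reagents that add atoms: tert-butyl hydroperoxide, CC(C)(C)OO
Why: Sharpless asymmetric epoxidation is directed by the allylic hydroxyl, so the allylsilane alkene is left alone; L-(+)-tartrate delivers oxygen to the face used in the epoxidation of geraniol to its (2S,3S)-epoxide, which sets both fully substituted carbons.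

Step 9
Reactants: 14 [(2S,3S)-3-{(3Z)-7-[(tert-butyldiphenylsilyl)oxy]-3-[(trimethylsilyl)methyl]hept-3-en-1-yl}-2,3-dimethyloxiran-2-yl]methanol
Product: 15 (2R,3S)-3-{(3Z)-7-[(tert-butyldiphenylsilyl)oxy]-3-[(trimethylsilyl)methyl]hept-3-en-1-yl}-2,3-dimethyloxirane-2-carbaldehyde
Conditions: Dess–Martin periodinane, NaHCO3, CH2Cl2, 0 °C
Reagents that add atoms: none
Why: Buffered Dess–Martin oxidation of a primary alcohol; the aldehyde has no α-hydrogen, so the epoxide stereocentres cannot epimerise (the descriptor at C-2 changes by priority only).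

Step 10
Reactants: 15 (2R,3S)-3-{(3Z)-7-[(tert-butyldiphenylsilyl)oxy]-3-[(trimethylsilyl)methyl]hept-3-en-1-yl}-2,3-dimethyloxirane-2-carbaldehyde
Product: 16 tert-butyl{[(4Z)-7-[(2S,3S)-3-ethenyl-2,3-dimethyloxiran-2-yl]-5-[(trimethylsilyl)methyl]hept-4-en-1-yl]oxy}diphenylsilane
Conditions: Ph3PCH3Br, KHMDS, THF, 0 °C; then 15, −78 → 0 °C
Reagents that add atoms: methyltriphenylphosphonium bromide, C[P+](c1ccccc1)(c1ccccc1)c1ccccc1.[Br-]
Why: Wittig methylenation of an α,β-epoxy aldehyde under salt-free, non-acidic conditions gives the vinyl epoxide without touching the epoxide.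

Step 11
Reactants: 16 tert-butyl{[(4Z)-7-[(2S,3S)-3-ethenyl-2,3-dimethyloxiran-2-yl]-5-[(trimethylsilyl)methyl]hept-4-en-1-yl]oxy}diphenylsilane
Product: 17 (1S,2S,3R)-3-{3-[(tert-butyldiphenylsilyl)oxy]propyl}-2-ethenyl-1,2-dimethyl-4-methylidenecyclohexan-1-ol
Conditions: Me2AlCl (1.5 equiv), CH2Cl2, −78 °C; Rochelle salt work-up
Reagents that add atoms: none
Why: Me2AlCl binds the epoxide oxygen and weakens the C2–O bond, which is tertiary and allylic, so the 2-(silylmethyl)alkene attacks C2 from the back through C3 while the C1–O bond stays intact, and the β-silyl cation then loses silicon to leave the exocyclic methylene (SE2′). The closest known reaction is the Lewis-acid cyclisation of epoxy allylsilanes to methylenecyclohexanols, a member of the epoxide-initiated cation–olefin cyclisations. The six-membered ring closes endo with respect to the epoxide (both epoxide carbons end in the ring; exo attack at C1 would give a cyclopentane) through a chair in which the C1–O bond is anti to the forming C2–C3 bond. C2 is set by inversion of the epoxide carbon and C1 is carried over, so both come from the Sharpless epoxide with its trans methyl groups; C3 is set by the alkene geometry, the arm trans to the tether lying equatorial in the chair. The step needs C2 to be chosen over C1 (the vinyl group secures this) and ring closure to outrun 1,2-shift or proton loss from the developing allyl cation (the intramolecular, strongly nucleophilic allylsilane, the mild proton-scavenging aluminium Lewis acid and −78 °C serve this); attack at the vinyl terminus would need an eight-membered ring.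

Step 12
Reactants: 17 (1S,2S,3R)-3-{3-[(tert-butyldiphenylsilyl)oxy]propyl}-2-ethenyl-1,2-dimethyl-4-methylidenecyclohexan-1-ol
Product: 18 {[(1S,2S,3R)-3-{3-[(tert-butyldiphenylsilyl)oxy]propyl}-2-ethenyl-1,2-dimethyl-4-methylidenecyclohexyl]oxy}triethylsilane
Conditions: TESOTf, 2,6-lutidine, CH2Cl2, −78 → 0 °C
Reagents that add atoms: triethylsilyl trifluoromethanesulfonate, CC[Si](CC)(CC)OS(=O)(=O)C(F)(F)F
Why: Silyl triflate and a hindered base silylate a tertiary alcohol; the ether keeps the hydroxyl out of the ylide and organometallic steps and comes off with fluoride at the end.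

Step 13
Reactants: 18 {[(1S,2S,3R)-3-{3-[(tert-butyldiphenylsilyl)oxy]propyl}-2-ethenyl-1,2-dimethyl-4-methylidenecyclohexyl]oxy}triethylsilane
Product: 20 (2S,3S,4S)-2-{3-[(tert-butyldiphenylsilyl)oxy]propyl}-3-ethenyl-3,4-dimethyl-4-[(triethylsilyl)oxy]cyclohexan-1-one, via spiro-epoxide 19 (not isolated)
Conditions: m-CPBA (1.05 equiv), NaHCO3, CH2Cl2, 0 °C; then H5IO6, THF/H2O, 0 °C
Reagents that add atoms: m-chloroperbenzoic acid, O=C(OO)c1cccc(Cl)c1; water, O
Why: Prilezhaev epoxidation picks the electron-richer 1,1-disubstituted alkene over the hindered monosubstituted vinyl group, and periodic acid cleaves the epoxide through its diol to the ketone; brief, cold treatment is meant to spare the silyl ethers and the α-stereocentre C3.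

Step 14
Reactants: 20 (2S,3S,4S)-2-{3-[(tert-butyldiphenylsilyl)oxy]propyl}-3-ethenyl-3,4-dimethyl-4-[(triethylsilyl)oxy]cyclohexan-1-one
Product: 21 {[(1S,2S,3S)-3-{3-[(tert-butyldiphenylsilyl)oxy]propyl}-4-(dibromomethylidene)-2-ethenyl-1,2-dimethylcyclohexyl]oxy}triethylsilane
Conditions: [Ph3PCHBr2]Br, t-BuOK, toluene, rt; then 20, rt → 60 °C
Reagents that add atoms: (dibromomethyl)triphenylphosphonium bromide, BrC(Br)[P+](c1ccccc1)(c1ccccc1)c1ccccc1.[Br-]
Why: Wittig-type dibromomethylenation with the preformed ylide Ph3P=CBr2 (Ramirez/Corey–Fuchs reagent) works on ketones and avoids the bromophosphonium species that attack silyl ethers; with the base consumed beforehand C3 should not epimerise.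

Step 15
Reactants: 21 {[(1S,2S,3S)-3-{3-[(tert-butyldiphenylsilyl)oxy]propyl}-4-(dibromomethylidene)-2-ethenyl-1,2-dimethylcyclohexyl]oxy}triethylsilane
Product: 22 (2Z)-2-bromo-2-[(2S,3S,4S)-2-{3-[(tert-butyldiphenylsilyl)oxy]propyl}-3-ethenyl-3,4-dimethyl-4-[(triethylsilyl)oxy]cyclohexylidene]ethan-1-ol
Conditions: Bu3SnCH2OH, Pd2(dba)3 (5 mol%), P(2-furyl)3, toluene, 90 °C
Reagents that add atoms: (tributylstannyl)methanol, CCCC[Sn](CCCC)(CCCC)CO
Why: Stille (Migita–Kosugi) hydroxymethylation; Pd(0) should insert into the less hindered C–Br bond, the one on the side of ring CH2-5 and away from the substituted C3, as in the mono-coupling of 1,1-dibromoalkenes, and the alkylated bromoalkene formed is less reactive than the dibromide.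

Step 16
Reactants: 22 (2Z)-2-bromo-2-[(2S,3S,4S)-2-{3-[(tert-butyldiphenylsilyl)oxy]propyl}-3-ethenyl-3,4-dimethyl-4-[(triethylsilyl)oxy]cyclohexylidene]ethan-1-ol
Product: 23 (2E)-2-[(2R,3S,4S)-2-{3-[(tert-butyldiphenylsilyl)oxy]propyl}-3-ethenyl-3,4-dimethyl-4-[(triethylsilyl)oxy]cyclohexylidene]propan-1-ol
Conditions: Me2Zn, Pd(Pt-Bu3)2 (5 mol%), THF, 0 → 50 °C
Reagents that add atoms: dimethylzinc, C[Zn]C
Why: Negishi coupling replaces the remaining, hindered bromine by methyl with retention, so methyl ends cis to C3 and CH2OH cis to C5, the geometry of the target enal.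

Step 17
Reactants: 24 geranyl chloride; 25 but-2-ynal
Product: 27 (6E)-7,11-dimethyldodeca-6,10-dien-2-yn-4-ol (racemic), via geranylbarium chloride 26 (not isolated)
Conditions: BaI2, lithium biphenylide, THF, rt (active barium); 24, −78 °C; then 25, −78 °C
Reagents that add atoms: none
Why: Allylbarium reagents (Yamamoto) add to aldehydes at the α-carbon with retention of the E-geometry, giving the linear homoallylic, propargylic alcohol in place of the branched adduct.

Step 18
Reactants: 27 (6E)-7,11-dimethyldodeca-6,10-dien-2-yn-4-ol (racemic)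
Product: 28 (6E)-7,11-dimethyldodeca-6,10-dien-2-yn-4-one
Conditions: Dess–Martin periodinane, NaHCO3, CH2Cl2, 0 °C
Reagents that add atoms: none
Why: Neutral Dess–Martin oxidation gives the ynone without base that could move the β,γ-alkene into conjugation.

Step 19
Reactants: 28 (6E)-7,11-dimethyldodeca-6,10-dien-2-yn-4-one
Product: 29 (4R,6E)-7,11-dimethyldodeca-6,10-dien-2-yn-4-ol
Conditions: (R,R)-Ru(TsDPEN)(p-cymene) (2 mol%), i-PrOH, rt
Reagents that add atoms: none
Why: Noyori asymmetric transfer hydrogenation of alkynyl ketones proceeds without added base and leaves alkenes and the alkyne untouched; the ligand sets the carbinol, the (R,R)-catalyst being expected to give the R-alcohol.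

Step 20
Reactants: 29 (4R,6E)-7,11-dimethyldodeca-6,10-dien-2-yn-4-ol
Product: 30 tert-butyl{[(4R,6E)-7,11-dimethyldodeca-6,10-dien-2-yn-4-yl]oxy}dimethylsilane
Conditions: TBSCl, imidazole, DMF, rt
Reagents that add atoms: tert-butyl(chloro)dimethylsilane, CC(C)(C)[Si](C)(C)Cl
Why: Silylation protects the carbinol through hydrozirconation, coupling and the later oxidation, and its bulk steers zirconium to the far alkyne carbon.

Step 21
Reactants: 30 tert-butyl{[(4R,6E)-7,11-dimethyldodeca-6,10-dien-2-yn-4-yl]oxy}dimethylsilane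
Product: 32 tert-butyl{[(2E,4R,6E)-2-iodo-7,11-dimethyldodeca-2,6,10-trien-4-yl]oxy}dimethylsilane, via alkenylzirconocene 31 (not isolated)
Conditions: Cp2Zr(H)Cl (2 equiv), THF, rt → 45 °C; then I2, 0 °C
Reagents that add atoms: iodine, II
Why: Schwartz hydrozirconation is a syn addition that, with excess reagent, places zirconium on the less hindered methyl-bearing alkyne carbon, and iodinolysis with retention gives the E-2-iodoalkene; trisubstituted alkenes do not react under these conditions.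

Step 22
Reactants: 23 (2E)-2-[(2R,3S,4S)-2-{3-[(tert-butyldiphenylsilyl)oxy]propyl}-3-ethenyl-3,4-dimethyl-4-[(triethylsilyl)oxy]cyclohexylidene]propan-1-ol; 32 tert-butyl{[(2E,4R,6E)-2-iodo-7,11-dimethyldodeca-2,6,10-trien-4-yl]oxy}dimethylsilane
Product: 34 (2E)-2-[(2R,3S,4S)-3-{(3E,5R,7E)-5-[(tert-butyldimethylsilyl)oxy]-3,8,12-trimethyltrideca-3,7,11-trien-1-yl}-2-{3-[(tert-butyldiphenylsilyl)oxy]propyl}-3,4-dimethyl-4-[(triethylsilyl)oxy]cyclohexylidene]propan-1-ol, via alkylborane 33 (not isolated)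
Conditions: 23, 9-BBN (3 equiv), THF, rt; then 32, Pd(dppf)Cl2 (10 mol%), AsPh3, Cs2CO3, DMF/H2O, rt
Reagents that add atoms: none
Why: 9-BBN hydroborates the vinyl group at its terminus (the tetrasubstituted alkene is inert and the hydroxyl is held as a borinate), and B-alkyl Suzuki–Miyaura coupling joins it to the iodoalkene with retention of the E-geometry.

Step 23
Reactants: 34 (2E)-2-[(2R,3S,4S)-3-{(3E,5R,7E)-5-[(tert-butyldimethylsilyl)oxy]-3,8,12-trimethyltrideca-3,7,11-trien-1-yl}-2-{3-[(tert-butyldiphenylsilyl)oxy]propyl}-3,4-dimethyl-4-[(triethylsilyl)oxy]cyclohexylidene]propan-1-ol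
Product: 35 (2E)-2-[(2R,3S,4S)-3-{(3E,5R,7E)-5-[(tert-butyldimethylsilyl)oxy]-3,8,12-trimethyltrideca-3,7,11-trien-1-yl}-2-{3-[(tert-butyldiphenylsilyl)oxy]propyl}-3,4-dimethyl-4-[(triethylsilyl)oxy]cyclohexylidene]propanal
Conditions: Dess–Martin periodinane, NaHCO3, CH2Cl2, 0 °C
Reagents that add atoms: none
Why: The only free hydroxyl, a primary allylic one, is oxidised to the tetrasubstituted enal under neutral conditions that leave the alkene geometry and the silyl ethers alone.

Step 24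
Reactants: 35 (2E)-2-[(2R,3S,4S)-3-{(3E,5R,7E)-5-[(tert-butyldimethylsilyl)oxy]-3,8,12-trimethyltrideca-3,7,11-trien-1-yl}-2-{3-[(tert-butyldiphenylsilyl)oxy]propyl}-3,4-dimethyl-4-[(triethylsilyl)oxy]cyclohexylidene]propanal
Product: 36 (2E)-2-[(2R,3S,4S)-4-hydroxy-3-[(3E,5R,7E)-5-hydroxy-3,8,12-trimethyltrideca-3,7,11-trien-1-yl]-2-(3-hydroxypropyl)-3,4-dimethylcyclohexylidene]propanal (CNP0417035.1)
Conditions: TBAF, AcOH (1:1), THF, 0 → 40 °C
Reagents that add atoms: none
Why: Fluoride removes the TBDPS, TBS and TES ethers in one operation, and the acetic acid buffer is meant to protect the enal and the allylic carbinol from base.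

**Compound list**

1 | 1,5-hexadiyne | C#CCCC#C | starting material
2 | lithium hexa-1,5-diyn-1-ide (not isolated) | [Li]C#CCCC#C | intermediate
3 | trimethyl(hexa-1,5-diyn-1-yl)silane | C[Si](C)(C)C#CCCC#C | intermediate
4 | 3-bromopropan-1-ol | OCCCBr | starting material
5 | (3-bromopropoxy)(tert-butyl)diphenylsilane | BrCCCO[Si](c1ccccc1)(c1ccccc1)C(C)(C)C | intermediate
6 | tert-butyl(3-iodopropoxy)diphenylsilane | ICCCO[Si](c1ccccc1)(c1ccccc1)C(C)(C)C | intermediate
7 | {(1Z)-2-[(trimethylsilyl)methyl]-6-(trimethylsilyl)hex-1-en-5-yn-1-yl}copper (not isolated) | C[Si](C)(C)C#CCC/C(C[Si](C)(C)C)=C/[Cu] | intermediate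
8 | tert-butyl{[(4Z)-5-[(trimethylsilyl)methyl]-9-(trimethylsilyl)non-4-en-8-yn-1-yl]oxy}diphenylsilane | C[Si](C)(C)C#CCC/C(C[Si](C)(C)C)=C/CCCO[Si](c1ccccc1)(c1ccccc1)C(C)(C)C | intermediate
9 | tert-butyl{[(4Z)-5-[(trimethylsilyl)methyl]non-4-en-8-yn-1-yl]oxy}diphenylsilane | C#CCC/C(C[Si](C)(C)C)=C/CCCO[Si](c1ccccc1)(c1ccccc1)C(C)(C)C | intermediate
10 | lithium acetylide of 9 (not isolated) | [Li]C#CCC/C(C[Si](C)(C)C)=C/CCCO[Si](c1ccccc1)(c1ccccc1)C(C)(C)C | intermediate
11 | (6Z)-10-[(tert-butyldiphenylsilyl)oxy]-6-[(trimethylsilyl)methyl]dec-6-en-2-yn-1-ol | OCC#CCC/C(C[Si](C)(C)C)=C/CCCO[Si](c1ccccc1)(c1ccccc1)C(C)(C)C | intermediate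
12 | cyclic alkenylmagnesium alkoxide from 11 (2,5-dihydro-1,2-oxamagnesole, methyl on C-4, chain on C-3; not isolated) | [Mg]1OCC(C)=C1CC/C(C[Si](C)(C)C)=C/CCCO[Si](c1ccccc1)(c1ccccc1)C(C)(C)C | intermediate
13 | (2E,6Z)-10-[(tert-butyldiphenylsilyl)oxy]-2,3-dimethyl-6-[(trimethylsilyl)methyl]deca-2,6-dien-1-ol | OC/C(C)=C(\C)CC/C(C[Si](C)(C)C)=C/CCCO[Si](c1ccccc1)(c1ccccc1)C(C)(C)C | intermediate
14 | [(2S,3S)-3-{(3Z)-7-[(tert-butyldiphenylsilyl)oxy]-3-[(trimethylsilyl)methyl]hept-3-en-1-yl}-2,3-dimethyloxiran-2-yl]methanol | OC[C@]1(C)O[C@@]1(C)CC/C(C[Si](C)(C)C)=C/CCCO[Si](c1ccccc1)(c1ccccc1)C(C)(C)C | intermediate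
15 | (2R,3S)-3-{(3Z)-7-[(tert-butyldiphenylsilyl)oxy]-3-[(trimethylsilyl)methyl]hept-3-en-1-yl}-2,3-dimethyloxirane-2-carbaldehyde | O=C[C@]1(C)O[C@@]1(C)CC/C(C[Si](C)(C)C)=C/CCCO[Si](c1ccccc1)(c1ccccc1)C(C)(C)C | intermediate
16 | tert-butyl{[(4Z)-7-[(2S,3S)-3-ethenyl-2,3-dimethyloxiran-2-yl]-5-[(trimethylsilyl)methyl]hept-4-en-1-yl]oxy}diphenylsilane | C=C[C@]1(C)O[C@@]1(C)CC/C(C[Si](C)(C)C)=C/CCCO[Si](c1ccccc1)(c1ccccc1)C(C)(C)C | intermediate
17 | (1S,2S,3R)-3-{3-[(tert-butyldiphenylsilyl)oxy]propyl}-2-ethenyl-1,2-dimethyl-4-methylidenecyclohexan-1-ol | C=C[C@@]1(C)[C@H](CCCO[Si](c2ccccc2)(c2ccccc2)C(C)(C)C)C(=C)CC[C@]1(C)O | intermediate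
18 | {[(1S,2S,3R)-3-{3-[(tert-butyldiphenylsilyl)oxy]propyl}-2-ethenyl-1,2-dimethyl-4-methylidenecyclohexyl]oxy}triethylsilane | C=C[C@@]1(C)[C@H](CCCO[Si](c2ccccc2)(c2ccccc2)C(C)(C)C)C(=C)CC[C@]1(C)O[Si](CC)(CC)CC | intermediate
19 | spiro-epoxide of 18 at the exocyclic methylene (1-oxaspiro[2.5]octane, both epimers at the spiro carbon; not isolated) | C=C[C@@]1(C)[C@H](CCCO[Si](c2ccccc2)(c2ccccc2)C(C)(C)C)C2(CO2)CC[C@]1(C)O[Si](CC)(CC)CC | intermediate
20 | (2S,3S,4S)-2-{3-[(tert-butyldiphenylsilyl)oxy]propyl}-3-ethenyl-3,4-dimethyl-4-[(triethylsilyl)oxy]cyclohexan-1-one | C=C[C@@]1(C)[C@H](CCCO[Si](c2ccccc2)(c2ccccc2)C(C)(C)C)C(=O)CC[C@]1(C)O[Si](CC)(CC)CC | intermediate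
21 | {[(1S,2S,3S)-3-{3-[(tert-butyldiphenylsilyl)oxy]propyl}-4-(dibromomethylidene)-2-ethenyl-1,2-dimethylcyclohexyl]oxy}triethylsilane | C=C[C@@]1(C)[C@H](CCCO[Si](c2ccccc2)(c2ccccc2)C(C)(C)C)C(=C(Br)Br)CC[C@]1(C)O[Si](CC)(CC)CC | intermediate
22 | (2Z)-2-bromo-2-[(2S,3S,4S)-2-{3-[(tert-butyldiphenylsilyl)oxy]propyl}-3-ethenyl-3,4-dimethyl-4-[(triethylsilyl)oxy]cyclohexylidene]ethan-1-ol | C=C[C@@]1(C)[C@H](CCCO[Si](c2ccccc2)(c2ccccc2)C(C)(C)C)/C(=C(\Br)CO)CC[C@]1(C)O[Si](CC)(CC)CC | intermediate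
23 | (2E)-2-[(2R,3S,4S)-2-{3-[(tert-butyldiphenylsilyl)oxy]propyl}-3-ethenyl-3,4-dimethyl-4-[(triethylsilyl)oxy]cyclohexylidene]propan-1-ol | C=C[C@@]1(C)[C@H](CCCO[Si](c2ccccc2)(c2ccccc2)C(C)(C)C)/C(=C(\C)CO)CC[C@]1(C)O[Si](CC)(CC)CC | intermediate
24 | geranyl chloride | CC(C)=CCC/C(C)=C/CCl | starting material
25 | but-2-ynal | CC#CC=O | starting material
26 | geranylbarium chloride (not isolated) | CC(C)=CCC/C(C)=C/C[Ba]Cl | intermediate
27 | (6E)-7,11-dimethyldodeca-6,10-dien-2-yn-4-ol (racemic) | CC(C)=CCC/C(C)=C/CC(O)C#CC | intermediate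
28 | (6E)-7,11-dimethyldodeca-6,10-dien-2-yn-4-one | CC(C)=CCC/C(C)=C/CC(=O)C#CC | intermediate
29 | (4R,6E)-7,11-dimethyldodeca-6,10-dien-2-yn-4-ol | CC(C)=CCC/C(C)=C/C[C@@H](O)C#CC | intermediate
30 | tert-butyl{[(4R,6E)-7,11-dimethyldodeca-6,10-dien-2-yn-4-yl]oxy}dimethylsilane | CC(C)=CCC/C(C)=C/C[C@@H](O[Si](C)(C)C(C)(C)C)C#CC | intermediate
31 | chlorobis(cyclopentadienyl)zirconium(IV) (E)-alkenyl adduct of 30, Zr on C-2 (not isolated) | CC(C)=CCC/C(C)=C/C[C@@H](O[Si](C)(C)C(C)(C)C)/C=C(\C)[Zr](Cl)(C1C=CC=C1)C1C=CC=C1 | intermediate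
32 | tert-butyl{[(2E,4R,6E)-2-iodo-7,11-dimethyldodeca-2,6,10-trien-4-yl]oxy}dimethylsilane | CC(C)=CCC/C(C)=C/C[C@@H](O[Si](C)(C)C(C)(C)C)/C=C(\C)I | intermediate
33 | B-alkyl-9-BBN from 23 (boron on the terminal carbon of the former vinyl group; allylic hydroxyl as its 9-BBN borinate; not isolated) | C12CCCC(CCC1)B2CC[C@@]1(C)[C@H](CCCO[Si](c2ccccc2)(c2ccccc2)C(C)(C)C)/C(=C(\C)COB2C3CCCC2CCC3)CC[C@]1(C)O[Si](CC)(CC)CC | intermediate
34 | (2E)-2-[(2R,3S,4S)-3-{(3E,5R,7E)-5-[(tert-butyldimethylsilyl)oxy]-3,8,12-trimethyltrideca-3,7,11-trien-1-yl}-2-{3-[(tert-butyldiphenylsilyl)oxy]propyl}-3,4-dimethyl-4-[(triethylsilyl)oxy]cyclohexylidene]propan-1-ol | CC(C)=CCC/C(C)=C/C[C@@H](O[Si](C)(C)C(C)(C)C)/C=C(\C)CC[C@@]1(C)[C@H](CCCO[Si](c2ccccc2)(c2ccccc2)C(C)(C)C)/C(=C(\C)CO)CC[C@]1(C)O[Si](CC)(CC)CC | intermediate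
35 | (2E)-2-[(2R,3S,4S)-3-{(3E,5R,7E)-5-[(tert-butyldimethylsilyl)oxy]-3,8,12-trimethyltrideca-3,7,11-trien-1-yl}-2-{3-[(tert-butyldiphenylsilyl)oxy]propyl}-3,4-dimethyl-4-[(triethylsilyl)oxy]cyclohexylidene]propanal | CC(C)=CCC/C(C)=C/C[C@@H](O[Si](C)(C)C(C)(C)C)/C=C(\C)CC[C@@]1(C)[C@H](CCCO[Si](c2ccccc2)(c2ccccc2)C(C)(C)C)/C(=C(\C)C=O)CC[C@]1(C)O[Si](CC)(CC)CC | intermediate
36 | (2E)-2-[(2R,3S,4S)-4-hydroxy-3-[(3E,5R,7E)-5-hydroxy-3,8,12-trimethyltrideca-3,7,11-trien-1-yl]-2-(3-hydroxypropyl)-3,4-dimethylcyclohexylidene]propanal | CC(C)=CCC/C(C)=C/C[C@@H](O)/C=C(\C)CC[C@@]1(C)[C@H](CCCO)/C(=C(\C)C=O)CC[C@]1(C)O | target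

**Count and risks**

Total steps: 24. Longest linear sequence: 18 steps (2–16 and 22–24, from 3-bromopropan-1-ol); step 1 supplies the diyne partner for step 4 and steps 17–21 make the side-chain iodide.

The three steps most likely to fail:

1. Step 11 (ring closure). Ionisation of the allylic C–O bond may run ahead of C–C bond formation, so that a free allyl cation loses the epoxide configuration at C2, or collapses by 1,2-shift or proton loss before the ring closes. The fallback sets out from epoxy aldehyde 15 and comes back at ketone 20. It replaces the vinyl group by an acrylate, whose γ,δ-epoxide is known to be opened at the γ-carbon in an SN2-type manner with inversion, and later trims the acrylate back to the vinyl group. Aldehyde 15 is olefinated with Ph3P=CHCO2Me (CH2Cl2, rt) to methyl (2E)-3-[(2S,3S)-3-{(3Z)-7-[(tert-butyldiphenylsilyl)oxy]-3-[(trimethylsilyl)methyl]hept-3-en-1-yl}-2,3-dimethyloxiran-2-yl]prop-2-enoate F1. BF3·OEt2 in CH2Cl2 at −78 °C closes the same ring to the acrylate-bearing methylenecyclohexanol F2. Silylation (TESOTf, 2,6-lutidine) gives the triethylsilyl ether F3. Ozonolysis (O3, CH2Cl2/MeOH, −78 °C; Me2S) cleaves the acrylate and the exocyclic methylene together to the keto aldehyde F4. One equivalent of Ph3P=CH2 at −78 °C methylenates the aldehyde in preference to the hindered ketone and gives 20, so steps 12 and 13 are not needed.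

2. Step 4 (carbocupration/alkylation). The silylmethyl group may transfer sluggishly from copper to the alkyne, and the alkenylcopper may be protonated or dimerise before it is alkylated by the unactivated iodide. The fallback sets out from alkyne 3 (with bromide 5) and comes back at 8. It builds the same trisubstituted alkene by syn-bromoboration and two cross-couplings. BBr3 (CH2Cl2, −78 °C → rt) followed by pinacol gives the (Z)-2-bromoalkenyl pinacol boronate F5. Negishi coupling at the C–Br bond with Me3SiCH2ZnCl (Pd(Pt-Bu3)2, THF) gives the (silylmethyl)alkenyl boronate F6 with retention. Alkyl–alkenyl Suzuki coupling of F6 with bromide 5 (Pd(OAc)2, P(t-Bu)2Me, KOt-Bu, tert-amyl alcohol) then gives 8, the arm again cis to CH2SiMe3.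

3. Step 15 (first coupling on the dibromoalkene). Oxidative addition may not discriminate enough between the two C–Br bonds, giving both alkene geometries, or a second coupling may follow the first. The fallback sets out from ketone 20 and comes back at allylic alcohol 23. It forms the tetrasubstituted alkene by carbonyl olefination and relies on separation instead of site selection. Horner–Wadsworth–Emmons reaction of 20 with diethyl (1-cyanoethyl)phosphonate (NaH, THF, 0 °C → reflux) gives the α-methyl alkylidene nitrile, from which the E-isomer F7 is separated (the other isomer can be re-equilibrated photochemically). DIBAL-H (toluene, −78 °C) and hydrolysis give the enal F8, and Luche reduction (NaBH4, CeCl3, MeOH, 0 °C) gives 23.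

**Further compounds**

F1 | step 11 | methyl (2E)-3-[(2S,3S)-3-{(3Z)-7-[(tert-butyldiphenylsilyl)oxy]-3-[(trimethylsilyl)methyl]hept-3-en-1-yl}-2,3-dimethyloxiran-2-yl]prop-2-enoate | COC(=O)/C=C/[C@]1(C)O[C@@]1(C)CC/C(C[Si](C)(C)C)=C/CCCO[Si](c1ccccc1)(c1ccccc1)C(C)(C)C
F2 | step 11 | analogue of 17 with an (E)-CH=CH–CO2Me group in place of the vinyl group | COC(=O)/C=C/[C@@]1(C)[C@H](CCCO[Si](c2ccccc2)(c2ccccc2)C(C)(C)C)C(=C)CC[C@]1(C)O
F3 | step 11 | triethylsilyl ether of F2 | COC(=O)/C=C/[C@@]1(C)[C@H](CCCO[Si](c2ccccc2)(c2ccccc2)C(C)(C)C)C(=C)CC[C@]1(C)O[Si](CC)(CC)CC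
F4 | step 11 | keto aldehyde: analogue of 20 with a formyl group in place of the vinyl group | O=C[C@@]1(C)[C@H](CCCO[Si](c2ccccc2)(c2ccccc2)C(C)(C)C)C(=O)CC[C@]1(C)O[Si](CC)(CC)CC
F5 | step 4 | 2-[(1Z)-2-bromo-6-(trimethylsilyl)hex-1-en-5-yn-1-yl]-4,4,5,5-tetramethyl-1,3,2-dioxaborolane | C[Si](C)(C)C#CCC/C(Br)=C/B1OC(C)(C)C(C)(C)O1
F6 | step 4 | 4,4,5,5-tetramethyl-2-{(1Z)-2-[(trimethylsilyl)methyl]-6-(trimethylsilyl)hex-1-en-5-yn-1-yl}-1,3,2-dioxaborolane | C[Si](C)(C)C#CCC/C(C[Si](C)(C)C)=C/B1OC(C)(C)C(C)(C)O1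
F7 | step 15 | (E)-α-methyl alkylidene nitrile: analogue of 23 with C≡N in place of CH2OH | C=C[C@@]1(C)[C@H](CCCO[Si](c2ccccc2)(c2ccccc2)C(C)(C)C)/C(=C(\C)C#N)CC[C@]1(C)O[Si](CC)(CC)CC
F8 | step 15 | (E)-enal: analogue of 23 with CHO in place of CH2OH | C=C[C@@]1(C)[C@H](CCCO[Si](c2ccccc2)(c2ccccc2)C(C)(C)C)/C(=C(\C)C=O)CC[C@]1(C)O[Si](CC)(CC)CC
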